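The data are simulated with made-up constants, and the scatter is random.

- The target in the east and north-west runs levelled at y = 41.5% of the substrate charged, the mean of the last readings, 41.4% and 41.7%. Those readings differ by 0.3 percentage points, less than the scatter of 1 point, although the solid charges were 20 mM and 15 mM.

| flask | substrate | first nucleophile | solid second nucleophile | remark | time |
|---|---|---|---|---|---|
| east | 8 mM | 14 mM (fed, over 30 s) | 20 mM | run made earlier |  |
| north-west | 8 mM | 14 mM (fed, over 30 s) | 15 mM | run made earlier |  |
| winter | 8.0 mM | 14.0 mM (fed, over 30 s) | 30.0 mM |  | 15 min |
| midnight | 12 mM | 14.0 mM (fed, over 30 s) | 30.0 mM |  | 15 min |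
| dusk | 20 mM | 14.0 mM (fed, over 30 s) | 30.0 mM |  | 15 min |
| dawn | 30 mM | 14.0 mM (fed, over 30 s) | 30.0 mM |  | 15 min |
| noon | 50 mM | 14.0 mM (fed, over 30 s) | 30.0 mM |  | 15 min |

- east (time / min: target / %): 1.33: 23.8; 2.50: 34.4; 4.00: 39.7; 5.00: 41.4
- north-west (time / min: target / %): 0.667: 14.2; 2.00: 35.8; 3.00: 37.8; 5.00: 41.7

(each reading ± 1 percentage point)

- at the start none of the solid second nucleophile is in solution
- "hardly changes" means that all values lie within two and a half points (for a concentration: within two and a half percent of the largest)

- [target] at the end for winter, midnight, dusk, dawn, noon, in this order
- the shape of the row from first to last (rises, then falls / falls, then rises / hardly changes / rises all the way / falls all the way)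

- I kept a ledger per substrate unit charged, and its second entry was my own assumption. The share y became target and drew one first nucleophile. The rest I booked as side product, formed when substrate attacks target, so each side product holds two substrate units but one first nucleophile.
- The ledger closed at a draw d, which is y plus half of the remainder, or 0.708 first nucleophile per substrate unit.
- For winter I took y to hold, which gave 3.32 mM target. My ledger for winter then drew 5.66 mM of the 14.0 mM first nucleophile and left 59.6% of it, with substrate as the limiting reagent.
- Dividing the charge by the draw gave the reach S* = 19.8 mM, the substrate charge at which the ledger, with y held at its reading, uses up the whole first nucleophile.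
- Dawn and noon stood above the reach, so I expected their extra substrate to find no first nucleophile and still attack target. I committed to a row that turned near S* and then fell.
- The forecast gave 3.4 mM, 8.5 mM, 12 mM, 13 mM and 13.5 mM, of shape "rises all the way", holding that “the first nucleophile (14 mM) becomes limiting” and the target levels off.
- The flask gave 3.49 mM, 4.17 mM, 4.95 mM, 2.84 mM and 0.155 mM, of shape "rises, then falls", with the turn at 22 mM.

    first nucleophile + intermediate → target (k = 8.00 M⁻¹ s⁻¹)
    substrate + target → side product (k = 1.20 M⁻¹ s⁻¹)
    2 second nucleophile → self-condensation product (k = 0.0180 M⁻¹ s⁻¹)
    solid second nucleophile ⇌ second nucleophile, rate k4*(cs4 - [second nucleophile]) while solid is left; crystals form when [second nucleophile] > cs4 (solubility = 1.40 mM, k = 0.00330 s⁻¹)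
    second nucleophile + intermediate → other capture product (k = 3.90 M⁻¹ s⁻¹)
    substrate → intermediate (k = 0.00590 s⁻¹)

- In winter, the step from first nucleophile and intermediate to target had 99% of its turnover behind it at 7.50 min, while the step from substrate and target to side product had half of its turnover done by 2.22 min. The winter flask stood at 15.0 min with 43.7% target, 55.0% side product counted as two, and 59% of the first nucleophile left, against my 59.6%. In the dawn flask, with 30 mM of substrate against the reach of 19.8 mM, the first nucleophile stood at 0% of its charge at 15.0 min, the target at 9.46% of the substrate charged, and the intermediate at 6.56%.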